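**Retrosynthetic overview**

1. Atom labels: lactone O1, C2 (C=O), C3, C4 (stereocentre), C5; C6 is the exocyclic =CH carrying ring A (3-hydroxy-4,5-dimethoxyphenyl); C7 is the CH2 carrying ring B (4-hydroxy-3-methoxyphenyl). Both phenols travel as TBS ethers and are freed last.
2. The E alkene C3=C6 is cut by aldol addition and elimination between the C3 enolate of (R)-lactone 9 and the O-silylated ring A aldehyde 11.
3. The lactone, the only ring made, is cut at C3–C4. The feature used is that C7–C4–C5 is the 3-arylpropyl chain of ring B: C4 is its central CH2 with two enantiotopic hydrogens, and an acetate carbon (C3) hung on the C5 oxygen sits in a 1,5-relation to them. A chiral dirhodium carboxamidate turns diazoacetate 8 into a carbenoid that inserts into one of these hydrogens.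
4. Diazoacetate 8 comes from bromoacetate 5 (N,N'-ditosylhydrazine, DBU), 5 from alcohol 3 and bromoacetyl bromide 4, and 3 from dihydroconiferyl alcohol 1 by bis-silylation and selective methanolysis of the alkyl silyl ether.

Key step: step 5

Remark: Rh2(4R-MPPIM)4 is dirhodium tetrakis[methyl (4R)-2-oxo-1-(3-phenylpropanoyl)imidazolidine-4-carboxylate], both rhodium atoms divalent. It is assumed to give the R lactone with 3-arylpropyl diazoacetates; this sense is to be confirmed on the first batch, and the mirror-image catalyst Rh2(4S-MPPIM)4 is used instead if it is reversed.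
Remark: the rhodium carbenoid of step 5 is catalyst-bound and is described in the Why line without a number.

**Route**

Step 1
Reactants: 1 3-(4-hydroxy-3-methoxyphenyl)propan-1-ol
Product: 2 tert-butyl{3-[4-(tert-butyldimethylsilyloxy)-3-methoxyphenyl]propoxy}dimethylsilane
Conditions: TBSCl (2.4 equiv), imidazole (5 equiv), DMF, 0 °C → rt
Reagents that add atoms: tert-butyldimethylsilyl chloride, CC(C)(C)[Si](C)(C)Cl
Why: Imidazole-promoted silylation takes both hydroxyl groups, so no phenol-versus-alcohol selectivity is needed at this stage.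

Step 2
Reactants: 2 tert-butyl{3-[4-(tert-butyldimethylsilyloxy)-3-methoxyphenyl]propoxy}dimethylsilane
Product: 3 3-[4-(tert-butyldimethylsilyloxy)-3-methoxyphenyl]propan-1-ol
Conditions: CSA (0.1 equiv), MeOH/CH2Cl2 (1:1), 0 °C
Reagents that add atoms: none
Why: Acid-catalysed methanolysis starts with protonation of the ether oxygen, so the basic, unhindered primary alkyl silyl ether should be cleaved while the much less basic aryl silyl ether next to the methoxy group survives (selective desilylation).

Step 3
Reactants: 3 3-[4-(tert-butyldimethylsilyloxy)-3-methoxyphenyl]propan-1-ol; 4 bromoacetyl bromide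
Product: 5 3-[4-(tert-butyldimethylsilyloxy)-3-methoxyphenyl]propyl bromoacetate
Conditions: BrCH2COBr (1.3 equiv), NaHCO3 (3 equiv), MeCN, 0 °C
Reagents that add atoms: none
Why: O-acylation of the primary alcohol by the acyl bromide (nucleophilic acyl substitution), with solid NaHCO3 taking up HBr so that the aryl silyl ether and the alkyl bromide stay intact.

Step 4
Reactants: 5 3-[4-(tert-butyldimethylsilyloxy)-3-methoxyphenyl]propyl bromoacetate
Product: 8 3-[4-(tert-butyldimethylsilyloxy)-3-methoxyphenyl]propyl diazoacetate, via N-alkylated ditosylhydrazine 6 (not isolated), via glyoxylate tosylhydrazone 7 (not isolated)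
Conditions: TsNHNHTs (2 equiv), DBU (5 equiv), THF, 0 °C, 15 min
Reagents that add atoms: N,N'-ditosylhydrazine, Cc1ccc(cc1)S(=O)(=O)NNS(=O)(=O)c1ccc(C)cc1
Why: Diazo formation by the ditosylhydrazine method, in which the hydrazine anion displaces bromide (SN2) to give 6, DBU eliminates p-toluenesulfinate across C–N to give tosylhydrazone 7, and the anion of 7 loses the second sulfinate in a Bamford–Stevens-type fragmentation; short contact at 0 °C in dry THF should leave the aryl silyl ether untouched.

Step 5
Reactants: 8 3-[4-(tert-butyldimethylsilyloxy)-3-methoxyphenyl]propyl diazoacetate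
Product: 9 (4R)-4-{[4-(tert-butyldimethylsilyloxy)-3-methoxyphenyl]methyl}oxolan-2-one
Conditions: Rh2(4R-MPPIM)4 (1 mol %), CH2Cl2, reflux, 8 added over 8 h (syringe pump)
Reagents that add atoms: none
Why: Rh2(4R-MPPIM)4 takes N2 out of 8, and the resulting electrophilic rhodium carbenoid at C3 inserts into one C–H bond of the central chain CH2 (the future C4) through a concerted, asynchronous three-centre transition state in which hydrogen shifts to C3 while C3–C4 forms and the catalyst is released. The closest known reaction type is the enantioselective intramolecular C–H insertion of primary alkyl diazoacetates under chiral dirhodium carboxamidate catalysis, for which unbranched 3-arylpropyl esters with alkoxy-substituted rings are the best-behaved substrates. The γ-lactone closes by 1,5-insertion, that is through the five-membered array C3–C2–O1–C5–C4, the mode normally preferred by ester-tethered carbenoids. C4 is the only new stereocentre and is under catalyst control: the four carboxamidate ligands place their ester groups and N-acyl arms so that the bound carbenoid can reach only one of the two enantiotopic hydrogens, and the 4R catalyst is expected to give R. The step must favour this position over the C5–H bonds (β-lactone), the benzylic C7–H bonds (δ-lactone), addition to the electron-rich ring B and carbene dimerisation. The low electrophilicity of the carboxamidate-bound carbenoid, the geometric preference for the five-membered array, the distance and silyl shielding of ring B, and slow addition of 8 to the refluxing catalyst solution should secure this.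

Step 6
Reactants: 10 3-hydroxy-4,5-dimethoxybenzaldehyde
Product: 11 3-(tert-butyldimethylsilyloxy)-4,5-dimethoxybenzaldehyde
Conditions: TBSCl (1.2 equiv), imidazole (2.5 equiv), DMF, rt
Reagents that add atoms: tert-butyldimethylsilyl chloride, CC(C)(C)[Si](C)(C)Cl
Why: Imidazole-promoted silylation of the only hydroxyl group; the aldehyde is inert under these conditions.

Step 7
Reactants: 9 (4R)-4-{[4-(tert-butyldimethylsilyloxy)-3-methoxyphenyl]methyl}oxolan-2-one; 11 3-(tert-butyldimethylsilyloxy)-4,5-dimethoxybenzaldehyde
Product: 13 (3S,4R)-3-{[3-(tert-butyldimethylsilyloxy)-4,5-dimethoxyphenyl](hydroxy)methyl}-4-{[4-(tert-butyldimethylsilyloxy)-3-methoxyphenyl]methyl}oxolan-2-one (both carbinol epimers), via lithium enolate 12 (not isolated)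
Conditions: LiN(iPr)2 (1.1 equiv), THF, −78 °C; then 11 (1.2 equiv), −78 °C; AcOH quench at −78 °C
Reagents that add atoms: none
Why: Lithium enolate aldol addition, in which LiN(iPr)2 deprotonates C3 (the only α-position) and the non-enolisable aldehyde adds to the enolate face anti to the C4 arylmethyl group, so C3 and C4 should become trans; the uncontrolled carbinol centre and C3 are both erased in step 8, and C4 is not acidic under these conditions.

Step 8
Reactants: 13 (3S,4R)-3-{[3-(tert-butyldimethylsilyloxy)-4,5-dimethoxyphenyl](hydroxy)methyl}-4-{[4-(tert-butyldimethylsilyloxy)-3-methoxyphenyl]methyl}oxolan-2-one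
Product: 15 (3E,4R)-3-{[3-(tert-butyldimethylsilyloxy)-4,5-dimethoxyphenyl]methylidene}-4-{[4-(tert-butyldimethylsilyloxy)-3-methoxyphenyl]methyl}oxolan-2-one, via mesylate 14 (not isolated)
Conditions: MsCl (1.5 equiv), Et3N (3 equiv), CH2Cl2, 0 °C; then DBU (2.5 equiv), 0 °C → rt
Reagents that add atoms: none
Why: Mesylation of the benzylic alcohol followed by base-induced E1cB elimination through the lactone enolate converts both carbinol epimers into the conjugated alkylidene lactone, and the E geometry (aryl anti to the lactone carbonyl) is expected to dominate as is usual for α-arylidene γ-lactones made this way; C4 is not touched.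

Step 9
Reactants: 15 (3E,4R)-3-{[3-(tert-butyldimethylsilyloxy)-4,5-dimethoxyphenyl]methylidene}-4-{[4-(tert-butyldimethylsilyloxy)-3-methoxyphenyl]methyl}oxolan-2-one
Product: 16 (3E,4R)-3-[(3-hydroxy-4,5-dimethoxyphenyl)methylidene]-4-[(4-hydroxy-3-methoxyphenyl)methyl]oxolan-2-one
Conditions: Bu4NF (2.4 equiv), AcOH (2.4 equiv), THF, 0 °C
Reagents that add atoms: none
Why: Fluoride-induced cleavage of both aryl silyl ethers (strong Si–F bond, phenoxide leaving group), buffered with acetic acid so that no free phenoxide or basic fluoride isomerises or adds to the alkylidene lactone.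

**Compound list**

1 | 3-(4-hydroxy-3-methoxyphenyl)propan-1-ol | COc1cc(CCCO)ccc1O | starting material
2 | tert-butyl{3-[4-(tert-butyldimethylsilyloxy)-3-methoxyphenyl]propoxy}dimethylsilane | COc1cc(CCCO[Si](C)(C)C(C)(C)C)ccc1O[Si](C)(C)C(C)(C)C | intermediate
3 | 3-[4-(tert-butyldimethylsilyloxy)-3-methoxyphenyl]propan-1-ol | COc1cc(CCCO)ccc1O[Si](C)(C)C(C)(C)C | intermediate
4 | bromoacetyl bromide | BrCC(Br)=O | starting material
5 | 3-[4-(tert-butyldimethylsilyloxy)-3-methoxyphenyl]propyl bromoacetate | COc1cc(CCCOC(=O)CBr)ccc1O[Si](C)(C)C(C)(C)C | intermediate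
6 | 3-[4-(tert-butyldimethylsilyloxy)-3-methoxyphenyl]propyl 2-[1,2-bis(p-tolylsulfonyl)hydrazinyl]acetate (not isolated) | COc1cc(CCCOC(=O)CN(NS(=O)(=O)c2ccc(C)cc2)S(=O)(=O)c2ccc(C)cc2)ccc1O[Si](C)(C)C(C)(C)C | intermediate
7 | 3-[4-(tert-butyldimethylsilyloxy)-3-methoxyphenyl]propyl glyoxylate p-toluenesulfonylhydrazone (not isolated) | COc1cc(CCCOC(=O)C=NNS(=O)(=O)c2ccc(C)cc2)ccc1O[Si](C)(C)C(C)(C)C | intermediate
8 | 3-[4-(tert-butyldimethylsilyloxy)-3-methoxyphenyl]propyl diazoacetate | COc1cc(CCCOC(=O)C=[N+]=[N-])ccc1O[Si](C)(C)C(C)(C)C | intermediate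
9 | (4R)-4-{[4-(tert-butyldimethylsilyloxy)-3-methoxyphenyl]methyl}oxolan-2-one | COc1cc(C[C@H]2COC(=O)C2)ccc1O[Si](C)(C)C(C)(C)C | intermediate
10 | 3-hydroxy-4,5-dimethoxybenzaldehyde | O=Cc1cc(O)c(OC)c(OC)c1 | starting material
11 | 3-(tert-butyldimethylsilyloxy)-4,5-dimethoxybenzaldehyde | O=Cc1cc(O[Si](C)(C)C(C)(C)C)c(OC)c(OC)c1 | intermediate
12 | lithium enolate of 9, lithium (4R)-4-{[4-(tert-butyldimethylsilyloxy)-3-methoxyphenyl]methyl}-4,5-dihydrofuran-2-olate (not isolated) | COc1cc(C[C@H]2COC(O[Li])=C2)ccc1O[Si](C)(C)C(C)(C)C | intermediate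
13 | (3S,4R)-3-{[3-(tert-butyldimethylsilyloxy)-4,5-dimethoxyphenyl](hydroxy)methyl}-4-{[4-(tert-butyldimethylsilyloxy)-3-methoxyphenyl]methyl}oxolan-2-one, both carbinol epimers | COc1cc(C[C@H]2COC(=O)[C@@H]2C(O)c2cc(O[Si](C)(C)C(C)(C)C)c(OC)c(OC)c2)ccc1O[Si](C)(C)C(C)(C)C | intermediate
14 | methanesulfonate of 13 at the carbinol oxygen, (3S,4R), both epimers (not isolated) | COc1cc(C[C@H]2COC(=O)[C@@H]2C(OS(C)(=O)=O)c2cc(O[Si](C)(C)C(C)(C)C)c(OC)c(OC)c2)ccc1O[Si](C)(C)C(C)(C)C | intermediate
15 | (3E,4R)-3-{[3-(tert-butyldimethylsilyloxy)-4,5-dimethoxyphenyl]methylidene}-4-{[4-(tert-butyldimethylsilyloxy)-3-methoxyphenyl]methyl}oxolan-2-one | COc1cc(C[C@H]2COC(=O)/C2=C/c2cc(O[Si](C)(C)C(C)(C)C)c(OC)c(OC)c2)ccc1O[Si](C)(C)C(C)(C)C | intermediate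
16 | (3E,4R)-3-[(3-hydroxy-4,5-dimethoxyphenyl)methylidene]-4-[(4-hydroxy-3-methoxyphenyl)methyl]oxolan-2-one | COc1cc(C[C@H]2COC(=O)/C2=C/c2cc(O)c(OC)c(OC)c2)ccc1O | target

**Step count**

Total steps: 9. Longest linear sequence: 8 (steps 1–5 and 7–9); step 6 is a one-step side branch.

**Steps most likely to fail**

1. Step 5. The carbenoid may discriminate poorly between the two enantiotopic hydrogens, or be diverted into addition to ring B, insertion at C5–H or dimerisation.
Fallback (auxiliary-controlled enolate alkylation; sets out from 3, returns at 9): alcohol 3 is oxidised with TEMPO (cat.) and PhI(OAc)2 in aqueous MeCN through 3-[4-(tert-butyldimethylsilyloxy)-3-methoxyphenyl]propanal F1 to 3-[4-(tert-butyldimethylsilyloxy)-3-methoxyphenyl]propanoic acid F2. Pivaloyl chloride and Et3N in THF convert the acid into the mixed pivalic anhydride F3, which acylates (S)-4-benzyl-1,3-oxazolidin-2-one in the presence of LiCl to give the N-acyl oxazolidinone F4. Enolisation with NaN(SiMe3)2 at −78 °C and alkylation with tert-butyl bromoacetate on the face away from the auxiliary benzyl group should give the (3R)-alkylated imide F5. LiBH4 in THF at 0 °C removes the auxiliary reductively to give the hydroxy tert-butyl ester F6, and TsOH (cat.) in toluene closes the lactone with loss of tert-butanol to give 9.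

2. Step 8. The elimination may lose geometric control (Z isomer), and the base may move the new double bond into the ring, which would also destroy C4.
Fallback (Horner–Wadsworth–Emmons olefination; sets out from 9, returns at 15, bypassing 13 and 14): the lithium enolate 12, made with LiN(iPr)2 (2.2 equiv) in THF at −78 °C, is trapped with diethyl chlorophosphate as the enol phosphate F7. On warming, the second equivalent of amide base converts F7 by 1,3-migration of phosphorus from oxygen to C3 into the α-phosphono lactone F8 (C4 unchanged in space). Deprotonation of F8 with NaH in THF at 0 °C and reaction with aldehyde 11 should give 15 directly, with the E geometry typical of stabilised phosphonate olefinations.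

3. Step 4. The large excess of amidine base may attack the aryl silyl ether, and the diazo ester may decompose during isolation.
Fallback (acylation with a preformed hydrazone acid chloride; sets out from 3, returns at 8, bypassing 5 and 6): alcohol 3 is acylated with the acid chloride of glyoxylic acid p-toluenesulfonylhydrazone (PhNMe2, CH2Cl2, 0 °C) to give tosylhydrazone 7, and Et3N added to the same flask fragments it to 8. No compound outside the list is formed (F0).

**Further compounds**

F1 | step 5 | 3-[4-(tert-butyldimethylsilyloxy)-3-methoxyphenyl]propanal | COc1cc(CCC=O)ccc1O[Si](C)(C)C(C)(C)C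
F2 | step 5 | 3-[4-(tert-butyldimethylsilyloxy)-3-methoxyphenyl]propanoic acid | COc1cc(CCC(=O)O)ccc1O[Si](C)(C)C(C)(C)C
F3 | step 5 | 3-[4-(tert-butyldimethylsilyloxy)-3-methoxyphenyl]propanoic 2,2-dimethylpropanoic anhydride | COc1cc(CCC(=O)OC(=O)C(C)(C)C)ccc1O[Si](C)(C)C(C)(C)C
F4 | step 5 | (4S)-4-benzyl-3-{3-[4-(tert-butyldimethylsilyloxy)-3-methoxyphenyl]propanoyl}-1,3-oxazolidin-2-one | COc1cc(CCC(=O)N2[C@@H](Cc3ccccc3)COC2=O)ccc1O[Si](C)(C)C(C)(C)C
F5 | step 5 | tert-butyl (3R)-4-[(4S)-4-benzyl-2-oxo-1,3-oxazolidin-3-yl]-3-{[4-(tert-butyldimethylsilyloxy)-3-methoxyphenyl]methyl}-4-oxobutanoate | COc1cc(C[C@H](CC(=O)OC(C)(C)C)C(=O)N2[C@@H](Cc3ccccc3)COC2=O)ccc1O[Si](C)(C)C(C)(C)C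
F6 | step 5 | tert-butyl (3R)-3-{[4-(tert-butyldimethylsilyloxy)-3-methoxyphenyl]methyl}-4-hydroxybutanoate | COc1cc(C[C@H](CC(=O)OC(C)(C)C)CO)ccc1O[Si](C)(C)C(C)(C)C
F7 | step 8 | diethyl (4R)-4-{[4-(tert-butyldimethylsilyloxy)-3-methoxyphenyl]methyl}-4,5-dihydrofuran-2-yl phosphate | COc1cc(C[C@H]2COC(OP(=O)(OCC)OCC)=C2)ccc1O[Si](C)(C)C(C)(C)C
F8 | step 8 | diethyl [(4S)-4-{[4-(tert-butyldimethylsilyloxy)-3-methoxyphenyl]methyl}-2-oxooxolan-3-yl]phosphonate, C3 epimers (descriptor S at C4 only because phosphorus raises the rank of C3) | COc1cc(C[C@H]2COC(=O)C2P(=O)(OCC)OCC)ccc1O[Si](C)(C)C(C)(C)C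
F0 | step 4 | none | none
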